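## Analysis of the target

The target is a 3,4-dihydroisocoumarin. Benzene ring A (C4a, C5–C8, C8a) is fused to δ-lactone ring B (C1, O2, C3, C4), ring A carries free phenols at C6 and C8, and C3 carries an undecyl chain with a secondary alcohol at C9′. There are two stereocentres, C3 (R) and C9′ (S). Eight methylene groups separate them, so neither can direct the other, and a diastereomer that is wrong at one centre would be practically inseparable from the target; each centre must therefore be made with high absolute control. C9′ is a carbinol flanked by ethyl and a long alkyl chain, too alike for a reliable ketone reduction, so it is best taken from a chiral building block. C3 is a carbinol between the benzylic CH2 (C4) and a chain CH2, again with little steric bias. The sensitive groups are the lactone (opened by hydroxide or alkoxide, and prone to β-elimination of O2 whenever C4 is deprotonated), the electron-rich resorcinol ring (oxidation, halogenation) and the 8-OH/C1=O chelate. The strategy rests on reading ring B as an acylated aldol: C3–C4 joins a benzylic nucleophile to an aldehyde carbon and O2–C1 acylates the resulting alkoxide. C1, C4 and ring A then map onto an enolisable homophthalic anhydride, and C3 with its chain onto an aldehyde. The cost is one extra carboxyl group at C4, which must be removed later without disturbing C3.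

## Retrosynthetic reasoning

Target 17 is first traced back to its protected form 16, with both phenols as methyl ethers and the C9′ alcohol as a silyl ether. No skeletal bond is cut. Methyl ethers are chosen because they survive electrophilic formylation, aldehyde oxidation, anhydride formation, amine catalysis and photoredox conditions. The silyl ether survives ozonolysis and the later steps and falls in the same Lewis-acid operation that frees the phenols.

Lactone 16 is traced back to acid 15 by putting a carboxyl group on C4. This is not a simplification in itself, but the carboxyl is what remains of an anhydride, and it makes the next disconnection possible. In the forward direction it has to leave through a C4 benzylic radical, so that no C4 anion is formed next to the C3–O2 bond and C3 keeps its configuration. Both C4 epimers of 15 are therefore usable.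

Acid 15 is cut at C3–C4 and O2–C1, giving anhydride 6 and aldehyde 13. These are the only two bonds of ring B that are neither part of ring A nor attached to the chain, so cutting them separates an arene fragment without stereocentres from a chain fragment that carries only C9′. The cut is convergent, and C3 is created in the bond-forming event itself. The forward reaction has to control the face of an unbranched aldehyde and close the ring on the aryl carbonyl of 6, which is the only closure that gives a six-membered ring, via adduct 14.

Anhydride 6 comes from diacid 5 by dehydration, and 5 from ester acid 4 by hydrolysis. Acid 4 comes from aldehyde 3 by oxidation, and 3 from commercial ester 1 by cutting the aryl–CHO bond. That bond lies ortho to the side chain and para to a methoxy group, where electrophilic formylation of 1 goes by itself through iminium salt 2. The ester in 1 protects the side-chain carboxyl during formylation.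

Aldehyde 13 comes from alkene 11 by oxidative cleavage of the terminal C=C, and 11 from alcohol 10 by silylation. Alcohol 10 is cut at C4–C5, next to the carbinol, into Grignard reagent 9 (from bromide 7) and epoxide 8. This takes C9′ of the target from a commercial enantiopure epoxide instead of from an asymmetric reaction on two nearly identical alkyl groups, and the forward ring opening at the CH2 of 8 does not touch the stereocentre.

## Alternatives that were turned down

Alternative 1: The disconnection is made in ring A, at C4a–C8a, and leads to the open-chain diketo-dioxinone A2, in which all carbons of the resorcylate and of the chain are already joined. In the forward key step a mild amine base would start an intramolecular aldol of the dioxinone α-carbon (future C8a) onto the far ketone (future C4a). Dehydration and enolisation would then give the acetonide-masked resorcylate A1.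
- For: the carbonyl positions of A2 fix the 6,8-oxygen pattern, the 6-OH is free, and the 8-oxygen sits in the dioxinone. Removal of the silyl groups and attack of the C3 hydroxyl on the dioxinone carbonyl would give 17 directly. No aryl ether has to be cleaved, so the endgame is milder than in the chosen route.
- Against: both stereocentres must be built into one linear acyl fragment before A2 is assembled, so C3 needs its own asymmetric step that adds nothing to the skeleton. A2 also holds a silyloxy group β to a ketone (the future C3 oxygen β to the future C4a carbonyl). The amine that drives the aromatisation can eliminate it by an E1cB path, and the C3 oxygen is then lost. Poly-β-carbonyl chains also tend to close to pyranones.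
- Comparison: the successive acylations needed for A2 make a longer and fully linear sequence. The chosen strategy offers convergence, an aromatic ring that is bought and not built, and C3 set by a catalyst in the ring-forming step. It pays for this with a harsher final deprotection.

Alternative 2: The disconnection cuts C4a–C4 and O2–C3 of an unsaturated lactone and leads to 2,4-dimethoxybenzoic acid A5 and the chain keto sulfoxonium ylide A4. In the forward key step a cationic Cp*Rh catalyst (trivalent rhodium) would activate the single ortho C–H bond of A5 under carboxylate direction, insert the carbene from A4 and cyclodehydrate to isocoumarin A3. Asymmetric hydrogenation of C3=C4 would then give 16.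
- For: ring B is reached in one step, A5 has only one ortho C–H bond so the regiochemistry is certain, and no extra carboxyl has to be removed. In step count and in certainty of ring formation this alternative is at least as strong as the chosen route.
- Against: C3 is only created afterwards, by hydrogenating a trisubstituted enol-ester double bond inside a flat, conjugated pyranone. Its two faces differ only through a flexible n-alkyl chain, and no coordinating group helps the catalyst. Electron-rich ortho-alkoxybenzoic acids such as A5 are also liable to protodecarboxylation under hot, silver-activated conditions.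
- Comparison: the chosen strategy forms the stereocentre in the same event that closes the ring, by face selection on a simple aldehyde carbonyl held by hydrogen bonds. It needs no precious metal and no pressure hydrogenation.

Alternative 3: The disconnection takes ring A apart at C5–C6, C7–C8 and C8–C8a, with C4a–C5 made by rearrangement, and leads to the enantiopure 4-diazoacetyl dihydropyranone A7 and ethoxyacetylene A8. In the forward key step irradiation of A7 would cause Wolff rearrangement to a vinylketene. This would add A8 in a [2+2] sense, open in a 4π process and close by 6π electrocyclisation to the phenol A6.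
- For: C3 is fixed early in a small lactone whose configuration can be checked before material is committed. Ring A is built with full regiocontrol and the two oxygens are differentiated (8-OH free, 6-OEt). On both points it is stronger than the chosen route.
- Against: A7 requires a 4-acyl dihydropyranone and a diazoketone homologation, which is a long linear preparation with a hazardous reagent. The vinylketene is conjugated with the lactone carbonyl and therefore electron-poor, so the cycloaddition must compete with ketene dimerisation and with the photochemistry of the unsaturated lactone. The 6-ethyl ether of A6 is harder to cleave than a methyl ether, so a boron tribromide step is still needed. A8 is volatile and labile.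
- Comparison: the chosen strategy is several steps shorter and convergent, and uses two robust fragments.

Key step: step 8

Assumption: the quinidine-derived squaramide is taken to direct the enol of 6 to the Si face of aldehyde 13, which gives 3R. If a trial shows the opposite sense, the quinine-derived pseudoenantiomer replaces it and nothing else changes.

## Route

Step 1
Reactants: 1 methyl 2-(3,5-dimethoxyphenyl)acetate
Product: 3 methyl 2-(2-formyl-3,5-dimethoxyphenyl)acetate, via aryl iminium chloride 2 (not isolated)
Conditions: POCl3, DMF, 0 °C → 60 °C; then ice–water, rt
Reagents that add atoms: N,N-dimethylformamide, CN(C)C=O (formyl carbon); water, O (formyl oxygen)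
Why: Vilsmeier–Haack formylation; the chloroiminium ion attacks the ring carbon ortho to the side chain, which is para to one methoxy group and ortho to the other, because the position between the two methoxy groups is more hindered. Hydrolysis of iminium salt 2 frees the aldehyde, and the ester α-CH2 is not nucleophilic enough to compete.

Step 2
Reactants: 3 methyl 2-(2-formyl-3,5-dimethoxyphenyl)acetate
Product: 4 2,4-dimethoxy-6-(2-methoxy-2-oxoethyl)benzoic acid
Conditions: NaClO2, NaH2PO4, 2-methyl-2-butene (excess), t-BuOH/THF/H2O, 0 °C → rt
Reagents that add atoms: sodium chlorite, [Na+].[O-]Cl=O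
Why: Pinnick oxidation; chlorous acid adds to the aldehyde and fragments to the acid, and the alkene traps the hypochlorous acid that would otherwise chlorinate the electron-rich ring. The methyl ester is untouched at this pH.

Step 3
Reactants: 4 2,4-dimethoxy-6-(2-methoxy-2-oxoethyl)benzoic acid
Product: 5 2-(carboxymethyl)-4,6-dimethoxybenzoic acid
Conditions: LiOH·H2O, THF/H2O, rt; then 1 M HCl
Reagents that add atoms: lithium hydroxide, [Li+].[OH-]
Why: Saponification of an unhindered aliphatic methyl ester by acyl substitution with hydroxide; acidification should precipitate the diacid.

Step 4
Reactants: 5 2-(carboxymethyl)-4,6-dimethoxybenzoic acid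
Product: 6 6,8-dimethoxyisochromane-1,3-dione
Conditions: Ac2O, toluene, reflux; crystallisation under exclusion of moisture
Reagents that add atoms: none
Why: Cyclodehydration through a mixed anhydride; the six-membered cyclic anhydride forms readily, and the absence of base avoids acetylation at the acidic C4.

Step 5
Reactants: 7 9-bromonon-1-ene; 8 (S)-2-ethyloxirane
Product: 10 (S)-tridec-12-en-3-ol, via non-8-en-1-ylmagnesium bromide 9 (not isolated)
Conditions: 7, Mg, THF, rt → 40 °C; then 8, CuBr·SMe2 (10 mol%), THF, −40 °C → 0 °C; then 1 M HCl
Reagents that add atoms: none
Why: Copper-catalysed opening of a terminal epoxide by a primary Grignard reagent, an SN2 attack at the unsubstituted CH2. The stereocentre of 8 is not involved and becomes C3 of 10 with unchanged (S) descriptor, since the attacked carbon keeps its rank above ethyl.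

Step 6
Reactants: 10 (S)-tridec-12-en-3-ol
Product: 11 (S)-tert-butyldimethyl(tridec-12-en-3-yloxy)silane
Conditions: TBSCl, imidazole, DMF, rt
Reagents that add atoms: tert-butyldimethylsilyl chloride, CC(C)(C)[Si](C)(C)Cl
Why: Standard silylation of a secondary alcohol through the N-silylimidazolium species; the resulting ether tolerates ozone, the amine catalyst and the photoredox step.

Step 7
Reactants: 11 (S)-tert-butyldimethyl(tridec-12-en-3-yloxy)silane
Product: 13 (S)-10-(tert-butyldimethylsilyloxy)dodecanal, via ozonide 12 (not isolated)
Conditions: O3, CH2Cl2, −78 °C; then PPh3, −78 °C → rt
Reagents that add atoms: ozone, [O-][O+]=O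
Why: Ozonolysis of a terminal alkene with reductive work-up; cycloaddition and cycloreversion give ozonide 12, which the phosphine reduces to the aldehyde. The aldehyde is used promptly to avoid air oxidation.

Step 8
Reactants: 6 6,8-dimethoxyisochromane-1,3-dione; 13 (S)-10-(tert-butyldimethylsilyloxy)dodecanal
Product: 15 (3R)-3-[(9S)-9-(tert-butyldimethylsilyloxy)undecyl]-6,8-dimethoxy-1-oxoisochromane-4-carboxylic acid (both C4 epimers), via aldol adduct 14 (not isolated)
Conditions: 3-{[3,5-bis(trifluoromethyl)phenyl]amino}-4-{[(9R)-6′-methoxycinchonan-9-yl]amino}cyclobut-3-ene-1,2-dione (10 mol%), MTBE, −15 °C; then dilute aq HCl wash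
Reagents that add atoms: none
Why: This is the squaramide-catalysed formal cycloaddition of an enolisable homophthalic anhydride with an aldehyde, that is, an aldol addition followed by lactonisation, which is a known organocatalytic reaction type. The quinuclidine nitrogen of the catalyst deprotonates 6 at C4, which is acidified by the adjacent anhydride carbonyl and ring A; the resulting ammonium and the squaramide N–H bonds hold the enolate and the carbonyl of 13 in one hydrogen-bonded assembly, and the enolate carbon adds to the aldehyde carbon to form C3–C4 in adduct 14. The alkoxide of 14 then attacks the aryl carbonyl C1 in a 6-exo-trig acyl substitution, which closes ring B through O2–C1 and releases the other anhydride carbonyl as the C4 carboxylate; attack on that other carbonyl would give a four-membered β-lactone and does not compete. C3 is the only stereocentre that matters, and it is set by the catalyst, which presents the Si face of the aldehyde to the enolate and so gives 3R; the C9′ centre is too remote to match or mismatch. C4 forms as a mixture of epimers, which is harmless because it becomes CH2 in step 9. The step needs enantiofacial control on an unbranched aldehyde and cross-addition in preference to self-condensation: the tertiary amine is too weak to enolise 13 but strong enough for the far more acidic anhydride, and the aldehyde is a better electrophile for the enolate than an anhydride carbonyl. The 8-methoxy group beside C1 may slow ring closure but cannot divert it, because the alkoxide has no other productive path.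

Step 9
Reactants: 15 (3R)-3-[(9S)-9-(tert-butyldimethylsilyloxy)undecyl]-6,8-dimethoxy-1-oxoisochromane-4-carboxylic acid (both C4 epimers)
Product: 16 (3R)-3-[(9S)-9-(tert-butyldimethylsilyloxy)undecyl]-6,8-dimethoxyisochroman-1-one
Conditions: 9-mesityl-10-phenylacridinium tetrafluoroborate (5 mol%), PhSSPh (10 mol%), i-Pr2NEt (20 mol%), CF3CH2OH, 450 nm LEDs, rt, degassed, N2
Reagents that add atoms: none
Why: Photoredox hydrodecarboxylation; the excited acridinium oxidises the carboxylate, loss of CO2 leaves a secondary benzylic radical at C4, and hydrogen-atom transfer from thiophenol (formed from the disulfide) gives the C4 methylene while the reduced acridine returns the thiyl radical to thiolate. Both C4 epimers converge on the same radical, C3 is never ionised, and the nearly neutral medium avoids the β-elimination of O2 that a basic or thermal decarboxylation would invite.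

Step 10
Reactants: 16 (3R)-3-[(9S)-9-(tert-butyldimethylsilyloxy)undecyl]-6,8-dimethoxyisochroman-1-one
Product: 17 (3R)-6,8-dihydroxy-3-[(9S)-9-hydroxyundecyl]isochroman-1-one
Conditions: BBr3 (excess), CH2Cl2, −78 °C → 0 °C; then H2O, 0 °C
Reagents that add atoms: none
Why: Boron tribromide ether cleavage; bromide attacks the methyl group of each boron-complexed aryl ether, the 8-methoxy group first with help from chelation to C1=O, and the silyl ether is cleaved to a borate that hydrolyses on work-up, so one operation should free all three hydroxyl groups. The secondary C3–O2 and C9′–O bonds are not expected to ionise at or below 0 °C, so neither stereocentre is touched.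

## Compound list

1 | methyl 2-(3,5-dimethoxyphenyl)acetate | COC(=O)Cc1cc(OC)cc(OC)c1 | starting material
2 | N-[2,4-dimethoxy-6-(2-methoxy-2-oxoethyl)benzylidene]-N-methylmethanaminium chloride | COC(=O)Cc1cc(OC)cc(OC)c1C=[N+](C)C.[Cl-] | intermediate (not isolated)
3 | methyl 2-(2-formyl-3,5-dimethoxyphenyl)acetate | COC(=O)Cc1cc(OC)cc(OC)c1C=O | intermediate
4 | 2,4-dimethoxy-6-(2-methoxy-2-oxoethyl)benzoic acid | COC(=O)Cc1cc(OC)cc(OC)c1C(=O)O | intermediate
5 | 2-(carboxymethyl)-4,6-dimethoxybenzoic acid | OC(=O)Cc1cc(OC)cc(OC)c1C(=O)O | intermediate
6 | 6,8-dimethoxyisochromane-1,3-dione | COc1cc(OC)c2C(=O)OC(=O)Cc2c1 | intermediate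
7 | 9-bromonon-1-ene | C=CCCCCCCCBr | starting material
8 | (S)-2-ethyloxirane | CC[C@H]1CO1 | starting material
9 | non-8-en-1-ylmagnesium bromide | C=CCCCCCCC[Mg]Br | intermediate (not isolated)
10 | (S)-tridec-12-en-3-ol | CC[C@H](O)CCCCCCCCC=C | intermediate
11 | (S)-tert-butyldimethyl(tridec-12-en-3-yloxy)silane | CC[C@H](O[Si](C)(C)C(C)(C)C)CCCCCCCCC=C | intermediate
12 | 3-[(9S)-9-(tert-butyldimethylsilyloxy)undecyl]-1,2,4-trioxolane (both ring epimers) | CC[C@H](O[Si](C)(C)C(C)(C)C)CCCCCCCCC1OCOO1 | intermediate (not isolated)
13 | (S)-10-(tert-butyldimethylsilyloxy)dodecanal | CC[C@H](O[Si](C)(C)C(C)(C)C)CCCCCCCCC=O | intermediate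
14 | 4-[(1R,10S)-10-(tert-butyldimethylsilyloxy)-1-hydroxydodecyl]-6,8-dimethoxyisochromane-1,3-dione (C4 epimers) | CC[C@H](O[Si](C)(C)C(C)(C)C)CCCCCCCC[C@@H](O)C1C(=O)OC(=O)c2c(OC)cc(OC)cc12 | intermediate (not isolated)
15 | (3R)-3-[(9S)-9-(tert-butyldimethylsilyloxy)undecyl]-6,8-dimethoxy-1-oxoisochromane-4-carboxylic acid (both C4 epimers) | CC[C@H](O[Si](C)(C)C(C)(C)C)CCCCCCCC[C@@H]1C(C(=O)O)c2cc(OC)cc(OC)c2C(=O)O1 | intermediate
16 | (3R)-3-[(9S)-9-(tert-butyldimethylsilyloxy)undecyl]-6,8-dimethoxyisochroman-1-one | CC[C@H](O[Si](C)(C)C(C)(C)C)CCCCCCCC[C@@H]1Cc2cc(OC)cc(OC)c2C(=O)O1 | intermediate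
17 | (3R)-6,8-dihydroxy-3-[(9S)-9-hydroxyundecyl]isochroman-1-one | CC[C@H](O)CCCCCCCC[C@@H]1Cc2cc(O)cc(O)c2C(=O)O1 | target

## Step count and risks

Total: 10 steps. Longest linear sequence: 7 steps (steps 1–4, then 8, 9 and 10); the chain arm takes steps 5–7 before joining at step 8.

Least certain steps:

**Step 8 (key step).**
- What may go wrong: poor facial selectivity on an unbranched, flexible aldehyde, which would give a C3 epimer that cannot be removed later. Lactonisation may also be slow at the C1 carbonyl, which is deactivated and shielded by the 8-methoxy group, so that the aldol adduct reverts. Base-induced self-condensation of the anhydride may consume it.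
- How to check: the C3 selectivity is best read on 16 by HPLC on a chiral stationary phase.
- Fallback: it sets out from 11 and returns at 16, and takes C3 from a resolved epoxide in place of the aldol. Epoxidation of 11 with mCPBA should give the oxirane F1 as a mixture at the new centre. Hydrolytic kinetic resolution with (R,R)-N,N′-bis(3,5-di-tert-butylsalicylidene)-1,2-cyclohexanediaminocobalt acetate (trivalent cobalt) and about half an equivalent of water should consume the (S)-oxirane and leave the (R)-epoxide F2. Opening of F2 at the CH2 with commercial 3,5-dimethoxyphenylmagnesium chloride under CuBr·SMe2 catalysis should give the alcohol F3. NBS in MeCN should brominate the ring ortho to the side chain and para to a methoxy group to give the bromide F4. Carbonylation of F4 (Pd(OAc)2, dppf, CO, Et3N, DMF, 90 °C) with capture of the acylpalladium by the C2 hydroxyl should close the lactone to 16. Steps 8 and 9 are then bypassed.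

**Step 9.**
- What may go wrong: unproductive quenching of the excited acridinium by the dimethoxyarene, which would slow the reaction. Trapping of the benzylic radical by traces of oxygen would oxidise C4. Amine-induced β-elimination would open the lactone.
- Fallback: Barton decarboxylation, which sets out from 15 and returns at 16. Coupling of 15 with N-hydroxypyridine-2-thione (DCC, DMAP cat., CH2Cl2, dark) should give the thiohydroxamate ester F5. Irradiation with visible light in the presence of t-BuSH should then fragment it in a radical chain to the same C4 radical, which the thiol reduces to 16.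

**Step 10.**
- What may go wrong: substitution of the C9′ oxygen by bromide through the dibromoborate. The less activated 6-methoxy group may be cleaved incompletely. At higher temperature the lactone may be cleaved at C3–O2.
- Fallback: separate the two deprotections and avoid a strong Lewis acid. It sets out from 16 and returns at 17. Sodium ethanethiolate in DMF at about 110 °C should demethylate both aryl ethers by SN2 attack on the methyl groups, which are activated by the ortho and para carbonyl, and give the diphenol silyl ether F6. HF·pyridine in THF should then remove the silyl group to give 17.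

**Step 2.**
- What may go wrong: ring chlorination of the electron-rich arene if the scavenger fails to keep pace. Conversion may also be slow because the aldehyde is hindered and deactivated.
- Fallback: install the carboxyl by carbonylation instead of formylation and oxidation. It sets out from 1 and returns at 4, bypassing steps 1 and 2. NBS in MeCN should brominate 1 ortho to the side chain to give the aryl bromide F7. Hydroxycarbonylation of F7 (Pd(OAc)2, Xantphos, CO, H2O, Et3N, dioxane, 90 °C) should give 4; partial hydrolysis of the aliphatic ester would not matter, because step 3 removes it.

## Further compounds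

F1 | step 8 | tert-butyldimethyl{[(3S)-11-(oxiran-2-yl)undecan-3-yl]oxy}silane (both oxirane epimers) | CC[C@H](O[Si](C)(C)C(C)(C)C)CCCCCCCCC1CO1
F2 | step 8 | tert-butyldimethyl{[(3S)-11-[(2R)-oxiran-2-yl]undecan-3-yl]oxy}silane | CC[C@H](O[Si](C)(C)C(C)(C)C)CCCCCCCC[C@@H]1CO1
F3 | step 8 | (2R,11S)-11-(tert-butyldimethylsilyloxy)-1-(3,5-dimethoxyphenyl)tridecan-2-ol | CC[C@H](O[Si](C)(C)C(C)(C)C)CCCCCCCC[C@@H](O)Cc1cc(OC)cc(OC)c1
F4 | step 8 | (2R,11S)-1-(2-bromo-3,5-dimethoxyphenyl)-11-(tert-butyldimethylsilyloxy)tridecan-2-ol | CC[C@H](O[Si](C)(C)C(C)(C)C)CCCCCCCC[C@@H](O)Cc1cc(OC)cc(OC)c1Br
F5 | step 9 | 2-thioxopyridin-1(2H)-yl (3R)-3-[(9S)-9-(tert-butyldimethylsilyloxy)undecyl]-6,8-dimethoxy-1-oxoisochromane-4-carboxylate (C4 epimers) | CC[C@H](O[Si](C)(C)C(C)(C)C)CCCCCCCC[C@@H]1C(C(=O)ON2C=CC=CC2=S)c2cc(OC)cc(OC)c2C(=O)O1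
F6 | step 10 | (3R)-3-[(9S)-9-(tert-butyldimethylsilyloxy)undecyl]-6,8-dihydroxyisochroman-1-one | CC[C@H](O[Si](C)(C)C(C)(C)C)CCCCCCCC[C@@H]1Cc2cc(O)cc(O)c2C(=O)O1
F7 | step 2 | methyl 2-(2-bromo-3,5-dimethoxyphenyl)acetate | COC(=O)Cc1cc(OC)cc(OC)c1Br
A1 | alternative 1 | 5-[(2R,11S)-2,11-bis(tert-butyldimethylsilyloxy)tridecyl]-7-hydroxy-2,2-dimethyl-4H-benzo[d][1,3]dioxin-4-one | CC[C@H](O[Si](C)(C)C(C)(C)C)CCCCCCCC[C@@H](O[Si](C)(C)C(C)(C)C)Cc1cc(O)cc2OC(C)(C)OC(=O)c12
A2 | alternative 1 | 6-[(6R,15S)-6,15-bis(tert-butyldimethylsilyloxy)-2,4-dioxoheptadecyl]-2,2-dimethyl-4H-1,3-dioxin-4-one | CC[C@H](O[Si](C)(C)C(C)(C)C)CCCCCCCC[C@@H](O[Si](C)(C)C(C)(C)C)CC(=O)CC(=O)CC1=CC(=O)OC(C)(C)O1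
A3 | alternative 2 | 3-[(9S)-9-(tert-butyldimethylsilyloxy)undecyl]-6,8-dimethoxy-1H-isochromen-1-one | CC[C@H](O[Si](C)(C)C(C)(C)C)CCCCCCCCC1=Cc2cc(OC)cc(OC)c2C(=O)O1
A4 | alternative 2 | (S)-11-(tert-butyldimethylsilyloxy)-1-[dimethyl(oxo)-λ6-sulfanylidene]tridecan-2-one | CC[C@H](O[Si](C)(C)C(C)(C)C)CCCCCCCCC(=O)C=S(C)(C)=O
A5 | alternative 2 | 2,4-dimethoxybenzoic acid | COc1ccc(C(=O)O)c(OC)c1
A6 | alternative 3 | (3R)-3-[(9S)-9-(tert-butyldimethylsilyloxy)undecyl]-6-ethoxy-8-hydroxyisochroman-1-one | CC[C@H](O[Si](C)(C)C(C)(C)C)CCCCCCCC[C@@H]1Cc2cc(OCC)cc(O)c2C(=O)O1
A7 | alternative 3 | (6R)-6-[(9S)-9-(tert-butyldimethylsilyloxy)undecyl]-4-(2-diazoacetyl)-5,6-dihydro-2H-pyran-2-one | CC[C@H](O[Si](C)(C)C(C)(C)C)CCCCCCCC[C@@H]1CC(C(=O)C=[N+]=[N-])=CC(=O)O1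
A8 | alternative 3 | ethoxyacetylene | CCOC#C
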